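## Analysis of the target

The target is a 3,6,7-trisubstituted coumarin (2H-chromen-2-one). Ring A carries a free hydroxyl at C7 and, next to it at C6, a reverse-prenyl group whose quaternary carbon bears two methyls and a vinyl group. The pyranone ring carries at C3 a ten-carbon chain joined through a methylene, C1′.

The chain holds a trisubstituted 2′,3′-oxirane (C2′ S, C3′ R, with C1′ and C4′ cis, so it is the oxide of a Z, neryl-type alkene) and a terminal 6′,7′-oxirane (C6′ R). C2′ and C3′ are tied together by their ring. C6′ is two methylenes away and must be set by a reagent. C2′ and C6′ sit in homologous environments but have opposite descriptors, so a single chiral oxidant acting on both alkenes of a neryl chain would be expected to give the wrong diastereomer.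

Sensitive groups are the two acid-labile oxiranes, the lactone, the oxidisable phenol, and the 1,1-dimethylallyl group ortho to a phenol, which rearranges or cyclises under acid or strong heating.

The hard region is C3–C1′–C2′. A carbanion on the precursor of C3 can open the oxirane (three-membered ring closure). A free carboxyl group on that carbon is a γ,δ-epoxy acid and can lactonise onto C2′.

The strategy rests on the position of the ring oxygen. O1 is bonded to C8a, which is ortho to C4a (the carbon carrying the C4=C3 alkene) and para to the quaternary substituent on C6. The other carbon ortho to C4a, C5, is flanked by that substituent. C8a is the carbon that coumarin biosynthesis oxygenates in a cinnamate, so ring A can be bought as a para-oxygenated benzaldehyde and the O1–C8a bond made last from a C–H bond.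

## Retrosynthetic reasoning

Compound numbers are those of the list after the steps.

**16 from 15 (O–Si).** The last bond cut is the O–Si bond of silyl ether 15. The C7 oxygen must be masked during the oxidative ring closure, because a free para-hydroxycinnamic acid would be oxidised at the phenol. A silyl ether keeps the ring electron-rich and is removed under buffered, non-acidic conditions that spare the lactone and both oxiranes.

**15 from 13 (O1–C8a).** Cutting the bond between the lactone oxygen and C8a turns the pyranone ring into the carboxyl group of the α-alkylcinnamic acid 13 and C8a into an aromatic C–H. The usual cut at the acyl C–O bond would need an ortho-hydroxybenzaldehyde with three different ring substituents; this cut lets ring A come from the symmetrical aldehyde 1. In the forward sense the carboxyl group must first be brought to the ring side of the alkene (Z acid 14) and then replace the ortho hydrogen under photocatalytic aerobic conditions. The step must choose the open ortho carbon over the one beside the quaternary group and must leave both oxiranes intact. No electron-rich alkene remains in the molecule at this stage.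

**13 from 12 (ester C–O).** The acid is carried as its allyl ester. Alkaline hydrolysis followed by acidification would endanger the aryl silyl ether and expose the γ,δ-epoxy acid to acid. An allyl ester is removed under neutral conditions with a zerovalent palladium catalyst.

**12 from 5 and 11 (C3=C4).** The alkene is cut by olefination. Aldehyde 5 supplies C4 and ring A; phosphonate 11 supplies C2, C3 and the whole side chain. The alkene geometry obtained is immaterial, since the key step equilibrates it. The forward reaction needs the phosphonate carbanion to add to the aldehyde faster than it attacks its own oxirane.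

**11 from 9 and 10 (future C3–C1′).** The commercial phosphonate 10 is the nucleophile and the side chain arrives as the primary triflate 9, with both oxiranes and all three stereocentres already in place. The cut is made at C1′ because it is the only chain carbon between C3 and C3′ that is neither stereogenic nor part of an oxirane.

**9 from 8, 7 and 6 (the oxirane C–O bonds).** Triflate 9 comes from alcohol 8. The 2′,3′-oxirane is traced to the Z allylic alcohol of nerol 6: the hydroxyl group directs a titanium–tartrate epoxidation to the 2,3-alkene only and sets 2S,3R in 7. The 6′,7′-oxirane is traced to the remaining trisubstituted alkene, epoxidised by a chiral dioxirane to give 8. Two different oxidants are needed because the two CH centres have opposite descriptors. The directed epoxidation comes first because it needs the free allylic alcohol and ignores the distal alkene.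

**5 from 4, 3, 1 and 2 (C6–quaternary carbon bond).** Silyl ether 5 comes from phenol 4. The aryl–quaternary carbon bond of 4 is cut by a retro-Claisen step to prenyl ether 3, made from 1 and 2. Because 1 has two equivalent ortho carbons and a blocked para carbon, the rearrangement can place the reverse-prenyl group in only one position.

## Alternatives that were turned down

**Alternative 1:** The disconnection is at the quaternary benzylic carbon, cutting its bonds to one methyl and to the vinyl group. In the forward key step, ketone A2 (a 2-acetylphenyl tert-butyl carbonate with a para silyloxy group) takes up CH3MgBr. The resulting tertiary alkoxide accepts the carbonate group from the neighbouring oxygen, the phenoxide expels it, and ortho-quinone methide A3 forms. CH2=CHMgBr then adds to A3 in conjugate fashion to give phenol A1.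
- For it: the quaternary carbon is built at a defined ring carbon with both ring oxygens present. There is no sigmatropic step, and the pyranone would close by ordinary lactonisation onto an existing oxygen. On certainty of ring closure this is stronger than the chosen route.
- Against it: A1 lacks the carbon that becomes C4. It would have to be introduced ortho to the silyloxy carbon and para to the free hydroxyl, on an acid-sensitive ortho-(1,1-dimethylallyl)phenol. The two oxygens then have to exchange roles (the silylated one is the future O1, the free one the future C7 hydroxyl). A2 itself needs two selective protections. The two Grignard additions must also be kept apart in time.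
- Comparison: several more operations are needed before phosphonate 11 can be used. The chosen route reaches aldehyde 5 in three steps with one protecting group and concentrates its risk in one late step.

**Alternative 2:** Ring A is disconnected across C5–C6 and C4a–C8a. Forward, the bis(silyloxy) ketene-acetal diene A5, bearing the 1,1-dimethylallyl group at its terminus, adds to methyl propiolate A6. Loss of methoxytrimethylsilane aromatises the adduct to resorcylate A4.
- For it: one step places all four substituents of ring A, with regiochemistry fixed by the polarity of diene and ynoate. The ester carbon is the future C4, and the hydrogen-bonded hydroxyl is easily distinguished from the other. On regiochemical certainty in ring A it is as strong as or stronger than the chosen route.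
- Against it: the diene terminus that must bond carries a fully substituted carbon, so the cycloaddition forms a bond beside a quaternary centre with a moderately reactive dienophile. The β-keto ester behind A5 must be made and doubly silylated. After A4 the ester must be adjusted to the aldehyde oxidation level with both phenols masked.
- Comparison: the aromatic half becomes roughly three times as long as in the chosen route, in order to build a benzene ring that can be purchased.

**Alternative 3:** Ring A is disconnected across C6–C7 and C7–C8, with C7 coming from carbon monoxide and the C8a–O bond from an acyloxy shift. Forward, the tertiary 3-acetoxy-1,4-enyne A8 reacts with [Rh(CO)2Cl]2 under CO. A 1,2-acetoxy shift gives a rhodium carbene, CO insertion gives a dienyl ketene, and six-electron electrocyclisation with tautomerisation gives phenol A7.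
- For it: A7 has the two oxygens differentiated (free C7 hydroxyl, acetate on the future O1) and the future C4 as a protected hydroxymethyl group. This is the best-differentiated ring A of the three.
- Against it: the electrocyclisation terminus carries the tert-alkyl group, which should slow the closure. The tertiary propargylic acetate can ionise or eliminate. The extra vinyl group is a second ligand for rhodium. A8 needs about five steps, and after A7 the sequence still needs oxidation at C4, protection, olefination, deacetylation and lactonisation.
- Comparison: it is the longest of the routes and depends on a precious metal under CO. The chosen route instead uses the symmetry of 1 and a single C–H oxidation.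

Key step: step 10

Remark: 11 is a mixture of epimers at the phosphorus-bearing carbon, and 12 and 13 may contain some Z isomer; both are harmless because that carbon becomes trigonal and step 10 begins by equilibrating the alkene geometry. Structures are written as the E isomers, and 10 and the D-fructose-derived ketone are taken as purchased.

## Route

Step 1
Reactants: 1 4-hydroxybenzaldehyde; 2 prenyl bromide (1-bromo-3-methylbut-2-ene)
Product: 3 4-[(3-methylbut-2-en-1-yl)oxy]benzaldehyde
Conditions: K2CO3, acetone, reflux
Reagents that add atoms: none
Why: Williamson ether synthesis; the phenoxide is alkylated at oxygen by the primary allylic bromide (SN2), and a carbonate base in acetone keeps C-alkylation and SN2′ attack minor.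

Step 2
Reactants: 3 4-[(3-methylbut-2-en-1-yl)oxy]benzaldehyde
Product: 4 4-hydroxy-3-(2-methylbut-3-en-2-yl)benzaldehyde
Conditions: EtOH/H2O 4:1, 130 °C, sealed vessel
Reagents that add atoms: none
Why: Aromatic Claisen rearrangement; the [3,3] shift moves the prenyl group with allylic inversion to an ortho carbon and tautomerisation restores the phenol. Both ortho carbons are equivalent and the para carbon is blocked, and the protic medium lowers the temperature needed, which should limit abnormal Claisen rearrangement and cyclisation of the product.

Step 3
Reactants: 4 4-hydroxy-3-(2-methylbut-3-en-2-yl)benzaldehyde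
Product: 5 4-{[tert-butyl(dimethyl)silyl]oxy}-3-(2-methylbut-3-en-2-yl)benzaldehyde
Conditions: TBSCl, imidazole, DMF, 40 °C
Reagents that add atoms: tert-butyldimethylsilyl chloride, CC(C)(C)[Si](C)(C)Cl
Why: Imidazole-promoted O-silylation of an acidic phenol; the neighbouring quaternary carbon slows the reaction but later shields the Si–O bond from nucleophiles.

Step 4
Reactants: 6 nerol ((2Z)-3,7-dimethylocta-2,6-dien-1-ol)
Product: 7 [(2S,3R)-3-methyl-3-(4-methylpent-3-en-1-yl)oxiran-2-yl]methanol
Conditions: Ti(OiPr)4, L-(+)-diethyl tartrate, t-BuOOH, 4 Å MS, CH2Cl2, −25 °C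
Reagents that add atoms: tert-butyl hydroperoxide, CC(C)(C)OO
Why: Sharpless asymmetric epoxidation; the titanium-bound allylic alkoxide restricts oxygen transfer to the 2,3-alkene, the L-(+)-tartrate ligand selects the face that gives 2S, and syn addition to the Z alkene then fixes C3 as R with C1 and C4 cis.

Step 5
Reactants: 7 [(2S,3R)-3-methyl-3-(4-methylpent-3-en-1-yl)oxiran-2-yl]methanol
Product: 8 [(2S,3R)-3-{2-[(2R)-3,3-dimethyloxiran-2-yl]ethyl}-3-methyloxiran-2-yl]methanol
Conditions: 1,2:4,5-di-O-isopropylidene-β-D-erythro-2,3-hexodiulo-2,6-pyranose (30 mol%), KHSO5 (as 2KHSO5·KHSO4·K2SO4), K2CO3, Bu4NHSO4, MeCN/CH2(OMe)2/aq. Na2B4O7 buffer, 0 °C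
Reagents that add atoms: potassium peroxymonosulfate, [K+].[O-]S(=O)(=O)OO
Why: Shi epoxidation; the dioxirane of the D-fructose-derived ketone attacks the remaining trisubstituted alkene through a spiro transition state from the face that gives 6R, the sense established for trisubstituted and trans alkenes, under reagent control and independent of the distant oxirane. Any diastereomer arising from imperfect control in step 4 or 5 should be removable at this stage.

Step 6
Reactants: 8 [(2S,3R)-3-{2-[(2R)-3,3-dimethyloxiran-2-yl]ethyl}-3-methyloxiran-2-yl]methanol
Product: 9 [(2S,3R)-3-{2-[(2R)-3,3-dimethyloxiran-2-yl]ethyl}-3-methyloxiran-2-yl]methyl trifluoromethanesulfonate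
Conditions: Tf2O, 2,6-lutidine, CH2Cl2, −78 °C; cold aqueous work-up, used at once without purification
Reagents that add atoms: trifluoromethanesulfonic anhydride, O=S(=O)(OS(=O)(=O)C(F)(F)F)C(F)(F)F
Why: O-sulfonylation of the primary alcohol with a hindered base; no bond to a stereocentre is touched, and oxiranylmethyl triflates of this kind are usable when kept cold and consumed immediately.

Step 7
Reactants: 9 [(2S,3R)-3-{2-[(2R)-3,3-dimethyloxiran-2-yl]ethyl}-3-methyloxiran-2-yl]methyl trifluoromethanesulfonate; 10 allyl diethylphosphonoacetate (prop-2-en-1-yl 2-(diethoxyphosphoryl)acetate)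
Product: 11 prop-2-en-1-yl 2-(diethoxyphosphoryl)-3-[(2S,3R)-3-{2-[(2R)-3,3-dimethyloxiran-2-yl]ethyl}-3-methyloxiran-2-yl]propanoate (both epimers at C2)
Conditions: 10 (excess), NaH, THF, 0 °C; then 9, −40 to 0 °C; NH4Cl quench
Reagents that add atoms: none
Why: C-alkylation of a phosphonoacetate carbanion (SN2) at the primary triflate carbon, which is far more electrophilic than either oxirane carbon; excess 10 suppresses dialkylation, and the new centre at C2 forms without control, which is harmless because it becomes trigonal in step 8.

Step 8
Reactants: 5 4-{[tert-butyl(dimethyl)silyl]oxy}-3-(2-methylbut-3-en-2-yl)benzaldehyde; 11 prop-2-en-1-yl 2-(diethoxyphosphoryl)-3-[(2S,3R)-3-{2-[(2R)-3,3-dimethyloxiran-2-yl]ethyl}-3-methyloxiran-2-yl]propanoate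
Product: 12 prop-2-en-1-yl (2E)-3-{4-[tert-butyl(dimethyl)silyl]oxy-3-(2-methylbut-3-en-2-yl)phenyl}-2-{[(2S,3R)-3-{2-[(2R)-3,3-dimethyloxiran-2-yl]ethyl}-3-methyloxiran-2-yl]methyl}prop-2-enoate
Conditions: NaH, THF, −20 °C; then 5, −20 to 0 °C
Reagents that add atoms: none
Why: Horner–Wadsworth–Emmons olefination; α-branched phosphonoacetates give mainly the E trisubstituted ester with aryl aldehydes. Addition to the aldehyde should outrun attack of the carbanion on its own oxirane, which would require displacement at a secondary carbon beside a quaternary one.

Step 9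
Reactants: 12 prop-2-en-1-yl (2E)-3-{4-[tert-butyl(dimethyl)silyl]oxy-3-(2-methylbut-3-en-2-yl)phenyl}-2-{[(2S,3R)-3-{2-[(2R)-3,3-dimethyloxiran-2-yl]ethyl}-3-methyloxiran-2-yl]methyl}prop-2-enoate
Product: 13 (2E)-3-{4-[tert-butyl(dimethyl)silyl]oxy-3-(2-methylbut-3-en-2-yl)phenyl}-2-{[(2S,3R)-3-{2-[(2R)-3,3-dimethyloxiran-2-yl]ethyl}-3-methyloxiran-2-yl]methyl}prop-2-enoic acid
Conditions: Pd(PPh3)4 (5 mol%), morpholine, THF, rt; work-up with pH 5.5 phosphate buffer, no silica, used at once
Reagents that add atoms: none
Why: Tsuji–Trost deallylation; zerovalent palladium ionises the allyl ester to a π-allyl complex and the carboxylate, and morpholine captures the allyl group. The neutral conditions leave the aryl silyl ether, both oxiranes and the vinyl group untouched.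

Step 10
Reactants: 13 (2E)-3-{4-[tert-butyl(dimethyl)silyl]oxy-3-(2-methylbut-3-en-2-yl)phenyl}-2-{[(2S,3R)-3-{2-[(2R)-3,3-dimethyloxiran-2-yl]ethyl}-3-methyloxiran-2-yl]methyl}prop-2-enoic acid
Product: 15 7-{[tert-butyl(dimethyl)silyl]oxy}-3-{[(2S,3R)-3-{2-[(2R)-3,3-dimethyloxiran-2-yl]ethyl}-3-methyloxiran-2-yl]methyl}-6-(2-methylbut-3-en-2-yl)-2H-chromen-2-one, via Z acid 14 (not isolated)
Conditions: (−)-riboflavin (5 mol%), O2 (1 atm), 2,6-lutidine (1.2 equiv), MeCN/MeOH 1:1, 402 nm LED, rt
Reagents that add atoms: none
Why: Triplet energy transfer from excited riboflavin interconverts 13 and its Z isomer 14; only 14 has the carboxyl group beside the ring, and its irreversible consumption drains the photostationary mixture. Single-electron oxidation by the excited flavin of the silyloxy-substituted arene (or of its carboxylate) then lets the carboxyl oxygen bond to the ortho ring carbon; loss of a second electron and a proton rearomatises, and O2 reoxidises the reduced flavin, ending as H2O2. The closest known reaction type is the flavin-photocatalysed isomerisation and oxidative cyclisation of cinnamic acids to coumarins, with the K2S2O8- or Cu(OAc)2-mediated dehydrogenative lactonisation of 2-arylbenzoic acids as its mechanistic relative. The pyranone ring closes by attack of oxygen on an aromatic carbon in a six-membered mode, formally 6-endo with respect to the C4a–C8a π bond. No stereocentre is formed, and the three existing ones are remote from the chromophore. Site selectivity between the two carbons ortho to the side chain is required: the one between the side chain and the quaternary 2-methylbut-3-en-2-yl group is shielded, so bonding should go to the open CH para to that group, which becomes C8a. Chemoselectivity is secured because the only alkene left for singlet oxygen is the hindered monosubstituted vinyl group, the ring substituents carry no benzylic hydrogen, and 2,6-lutidine keeps the medium non-acidic for the oxiranes.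

Step 11
Reactants: 15 7-{[tert-butyl(dimethyl)silyl]oxy}-3-{[(2S,3R)-3-{2-[(2R)-3,3-dimethyloxiran-2-yl]ethyl}-3-methyloxiran-2-yl]methyl}-6-(2-methylbut-3-en-2-yl)-2H-chromen-2-one
Product: 16 3-{[(2S,3R)-3-{2-[(2R)-3,3-dimethyloxiran-2-yl]ethyl}-3-methyloxiran-2-yl]methyl}-7-hydroxy-6-(2-methylbut-3-en-2-yl)-2H-chromen-2-one
Conditions: Bu4NF, AcOH, THF, 0 °C
Reagents that add atoms: none
Why: Fluoride-induced cleavage of the aryl silyl ether; acetic acid buffers the phenoxide so that the lactone is not opened, and the oxiranes are inert to buffered fluoride.

## Compound list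

1 | 4-hydroxybenzaldehyde | O=Cc1ccc(O)cc1 | starting material
2 | prenyl bromide (1-bromo-3-methylbut-2-ene) | CC(C)=CCBr | starting material
3 | 4-[(3-methylbut-2-en-1-yl)oxy]benzaldehyde | CC(C)=CCOc1ccc(C=O)cc1 | intermediate
4 | 4-hydroxy-3-(2-methylbut-3-en-2-yl)benzaldehyde | C=CC(C)(C)c1cc(C=O)ccc1O | intermediate
5 | 4-{[tert-butyl(dimethyl)silyl]oxy}-3-(2-methylbut-3-en-2-yl)benzaldehyde | C=CC(C)(C)c1cc(C=O)ccc1O[Si](C)(C)C(C)(C)C | intermediate
6 | nerol | CC(C)=CCC/C(C)=C\CO | starting material
7 | [(2S,3R)-3-methyl-3-(4-methylpent-3-en-1-yl)oxiran-2-yl]methanol | OC[C@@H]1O[C@]1(C)CCC=C(C)C | intermediate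
8 | [(2S,3R)-3-{2-[(2R)-3,3-dimethyloxiran-2-yl]ethyl}-3-methyloxiran-2-yl]methanol | OC[C@@H]1O[C@]1(C)CC[C@H]1OC1(C)C | intermediate
9 | [(2S,3R)-3-{2-[(2R)-3,3-dimethyloxiran-2-yl]ethyl}-3-methyloxiran-2-yl]methyl trifluoromethanesulfonate | FC(F)(F)S(=O)(=O)OC[C@@H]1O[C@]1(C)CC[C@H]1OC1(C)C | intermediate
10 | allyl diethylphosphonoacetate | C=CCOC(=O)CP(=O)(OCC)OCC | starting material
11 | prop-2-en-1-yl 2-(diethoxyphosphoryl)-3-[(2S,3R)-3-{2-[(2R)-3,3-dimethyloxiran-2-yl]ethyl}-3-methyloxiran-2-yl]propanoate (epimers at C2) | C=CCOC(=O)C(C[C@@H]1O[C@]1(C)CC[C@H]1OC1(C)C)P(=O)(OCC)OCC | intermediate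
12 | prop-2-en-1-yl (2E)-3-{4-[tert-butyl(dimethyl)silyl]oxy-3-(2-methylbut-3-en-2-yl)phenyl}-2-{[(2S,3R)-3-{2-[(2R)-3,3-dimethyloxiran-2-yl]ethyl}-3-methyloxiran-2-yl]methyl}prop-2-enoate | C=CC(C)(C)c1cc(/C=C(\C[C@@H]2O[C@]2(C)CC[C@H]2OC2(C)C)C(=O)OCC=C)ccc1O[Si](C)(C)C(C)(C)C | intermediate
13 | (2E)-3-{4-[tert-butyl(dimethyl)silyl]oxy-3-(2-methylbut-3-en-2-yl)phenyl}-2-{[(2S,3R)-3-{2-[(2R)-3,3-dimethyloxiran-2-yl]ethyl}-3-methyloxiran-2-yl]methyl}prop-2-enoic acid | C=CC(C)(C)c1cc(/C=C(\C[C@@H]2O[C@]2(C)CC[C@H]2OC2(C)C)C(=O)O)ccc1O[Si](C)(C)C(C)(C)C | intermediate
14 | (2Z)-3-{4-[tert-butyl(dimethyl)silyl]oxy-3-(2-methylbut-3-en-2-yl)phenyl}-2-{[(2S,3R)-3-{2-[(2R)-3,3-dimethyloxiran-2-yl]ethyl}-3-methyloxiran-2-yl]methyl}prop-2-enoic acid | C=CC(C)(C)c1cc(/C=C(/C[C@@H]2O[C@]2(C)CC[C@H]2OC2(C)C)C(=O)O)ccc1O[Si](C)(C)C(C)(C)C | intermediate (not isolated)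
15 | 7-{[tert-butyl(dimethyl)silyl]oxy}-3-{[(2S,3R)-3-{2-[(2R)-3,3-dimethyloxiran-2-yl]ethyl}-3-methyloxiran-2-yl]methyl}-6-(2-methylbut-3-en-2-yl)-2H-chromen-2-one | C=CC(C)(C)c1cc2cc(C[C@@H]3O[C@]3(C)CC[C@H]3OC3(C)C)c(=O)oc2cc1O[Si](C)(C)C(C)(C)C | intermediate
16 | 3-{[(2S,3R)-3-{2-[(2R)-3,3-dimethyloxiran-2-yl]ethyl}-3-methyloxiran-2-yl]methyl}-7-hydroxy-6-(2-methylbut-3-en-2-yl)-2H-chromen-2-one | C=CC(C)(C)c1cc2cc(C[C@@H]3O[C@]3(C)CC[C@H]3OC3(C)C)c(=O)oc2cc1O | target

## Step count and least certain steps

Total: 11 steps. Longest linear sequence: 8 steps (6 → 7 → 8 → 9 → 11 → 12 → 13 → 15 → 16). The aromatic branch (1 → 5) is 3 steps.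

**Step 10 (key step).** Several processes could divert it.
- The carboxyl oxygen could bond to the ring carbon para to the silyloxy group instead of ortho. That is the electronically favoured site in the oxidised arene and would give a five-membered spirolactone with loss of the silyl group.
- The oxidised intermediate could lose a proton from C1′, followed by opening of the adjacent oxirane.
- Oxidation could be sluggish, since a silyloxy group is a weaker donor than an alkoxy group.
- The carboxyl group could open the 2′,3′-oxirane if the medium turns acidic.

Fallback, with the lactone oxygen installed before ring closure: it sets out from aldehyde 5. The formyl group is masked in the flask as its lithium α-amino alkoxide (lithium N,N,N′-trimethylethylenediamide), n-BuLi removes the ring hydrogen ortho to it on the open side, and B(OMe)3 followed by mild acid gives the boronic acid F1. Oxidation with H2O2 gives the salicylaldehyde F2. Olefination of F2 with 11 (two equivalents of NaH) gives the ortho-hydroxycinnamate F3. Its Z portion lactonises directly. Irradiation of the E portion (365 nm, or riboflavin at 402 nm under argon, energy transfer only) isomerises it so that the phenol oxygen closes onto the ester with loss of allyl alcohol. The route is rejoined at 15.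

**Step 8.** The phosphonate carbanion may open its own oxirane in a three-membered ring closure to a cyclopropane before it meets the electron-rich, slowly reacting aldehyde. Fallback with a neutral ylide: it sets out from triflate 9, which alkylates two equivalents of allyl (triphenyl-λ5-phosphanylidene)acetate (CH2Cl2, −20 °C to rt; the second equivalent deprotonates the phosphonium salt) to give the substituted ylide F4. Wittig reaction of F4 with 5 in toluene at 80–90 °C rejoins the route at 12.

**Step 6 (and its use in step 7).** The triflate may ionise with participation of the neighbouring oxirane oxygen and decompose before it is alkylated. Fallback with a stable halide: it sets out from alcohol 8. Appel iodination (I2, PPh3, imidazole, 0 °C) gives the epoxy iodide F5, which can be purified and alkylates the sodium salt of 10 in DMF at rt. The route is rejoined at 11.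

**Step 2.** The ortho-(1,1-dimethylallyl)phenol formed may react further at the rearrangement temperature, by abnormal Claisen rearrangement, cyclisation to a dihydrobenzofuran, or loss of the prenyl group. Fallback with acylative interception: it sets out from ether 3, which is heated in N,N-diethylaniline with butanoic anhydride at 190 °C so that the phenol is captured as it forms, giving the butanoate F6. Methanolysis (K2CO3, MeOH, rt) rejoins the route at 4.

**Step 9.** The liberated carboxyl group is γ,δ to the 2′,3′-oxirane and may open it during concentration or handling of the free acid. Fallback without ever protonating the carboxylate: it sets out from ester 12, which is deallylated with Pd(PPh3)4 and sodium 4-methylbenzenesulfinate in THF/MeOH. This gives the sodium carboxylate F7 directly. F7 is used as the salt in the photochemical step (no lutidine), and the route is rejoined at 15.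

## Further compounds

F1 | step 10 | {5-[tert-butyl(dimethyl)silyl]oxy-2-formyl-4-(2-methylbut-3-en-2-yl)phenyl}boronic acid | OB(O)c1cc(O[Si](C)(C)C(C)(C)C)c(C(C)(C)C=C)cc1C=O
F2 | step 10 | 4-{[tert-butyl(dimethyl)silyl]oxy}-2-hydroxy-5-(2-methylbut-3-en-2-yl)benzaldehyde | C=CC(C)(C)c1cc(C=O)c(O)cc1O[Si](C)(C)C(C)(C)C
F3 | step 10 | prop-2-en-1-yl (2E)-3-{4-[tert-butyl(dimethyl)silyl]oxy-2-hydroxy-5-(2-methylbut-3-en-2-yl)phenyl}-2-{[(2S,3R)-3-{2-[(2R)-3,3-dimethyloxiran-2-yl]ethyl}-3-methyloxiran-2-yl]methyl}prop-2-enoate | C=CC(C)(C)c1cc(/C=C(\C[C@@H]2O[C@]2(C)CC[C@H]2OC2(C)C)C(=O)OCC=C)c(O)cc1O[Si](C)(C)C(C)(C)C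
F4 | step 8 | prop-2-en-1-yl 3-[(2S,3R)-3-{2-[(2R)-3,3-dimethyloxiran-2-yl]ethyl}-3-methyloxiran-2-yl]-2-(triphenyl-λ5-phosphanylidene)propanoate | C=CCOC(=O)C(C[C@@H]1O[C@]1(C)CC[C@H]1OC1(C)C)=P(c1ccccc1)(c1ccccc1)c1ccccc1
F5 | step 6 | (2R,3R)-3-{2-[(2R)-3,3-dimethyloxiran-2-yl]ethyl}-2-(iodomethyl)-3-methyloxirane | IC[C@@H]1O[C@]1(C)CC[C@H]1OC1(C)C
F6 | step 2 | 4-formyl-2-(2-methylbut-3-en-2-yl)phenyl butanoate | CCCC(=O)Oc1ccc(C=O)cc1C(C)(C)C=C
F7 | step 9 | sodium (2E)-3-{4-[tert-butyl(dimethyl)silyl]oxy-3-(2-methylbut-3-en-2-yl)phenyl}-2-{[(2S,3R)-3-{2-[(2R)-3,3-dimethyloxiran-2-yl]ethyl}-3-methyloxiran-2-yl]methyl}prop-2-enoate | C=CC(C)(C)c1cc(/C=C(\C[C@@H]2O[C@]2(C)CC[C@H]2OC2(C)C)C(=O)[O-])ccc1O[Si](C)(C)C(C)(C)C.[Na+]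
A1 | alternative 1 | 5-{[tert-butyl(dimethyl)silyl]oxy}-2-(2-methylbut-3-en-2-yl)phenol | C=CC(C)(C)c1ccc(O[Si](C)(C)C(C)(C)C)cc1O
A2 | alternative 1 | 2-acetyl-5-{[tert-butyl(dimethyl)silyl]oxy}phenyl tert-butyl carbonate | CC(=O)c1ccc(O[Si](C)(C)C(C)(C)C)cc1OC(=O)OC(C)(C)C
A3 | alternative 1 | 3-{[tert-butyl(dimethyl)silyl]oxy}-6-(propan-2-ylidene)cyclohexa-2,4-dien-1-one | CC(C)=C1C=CC(O[Si](C)(C)C(C)(C)C)=CC1=O
A4 | alternative 2 | methyl 2,4-dihydroxy-5-(2-methylbut-3-en-2-yl)benzoate | COC(=O)c1cc(C(C)(C)C=C)c(O)cc1O
A5 | alternative 2 | 1-methoxy-5,5-dimethyl-1,3-bis(trimethylsilyloxy)hepta-1,3,6-triene | COC(O[Si](C)(C)C)=CC(O[Si](C)(C)C)=CC(C)(C)C=C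
A6 | alternative 2 | methyl propiolate | C#CC(=O)OC
A7 | alternative 3 | 2-({[tert-butyl(dimethyl)silyl]oxy}methyl)-5-hydroxy-4-(2-methylbut-3-en-2-yl)phenyl acetate | C=CC(C)(C)c1cc(CO[Si](C)(C)C(C)(C)C)c(OC(C)=O)cc1O
A8 | alternative 3 | (4E)-3-({[tert-butyl(dimethyl)silyl]oxy}methyl)-6,6-dimethylocta-4,7-dien-1-yn-3-yl acetate (racemic) | C#CC(CO[Si](C)(C)C(C)(C)C)(OC(C)=O)/C=C/C(C)(C)C=C
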